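Readings and results are simulated for an exercise, noise included.

The elm run cannot show its own peak of target, since its readings stop at 3.00 min with 34.6% of the substrate still there, so reckon with rates. With the gas held, replace the curved substrate loss by its mean: k̄ = 0.367 min⁻¹, the mean pseudo-first-order constant of substrate, the slope of ln(substrate) between the first and last readings. Its half-life is 1.89 min.

| flask | substrate | gas phase | remark | time |
|---|---|---|---|---|
| elm | 22 mM | 24 mM (held) | run made earlier |  |
| flask | 44 mM | 24 mM (held) |  | 15 min |

elm run (percent of the substrate charged)

| time / min | target / % | substrate / % |
|---|---|---|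
| 0.667 | 9.3 | 81.4 |
| 1.33 | 16.7 | 63.3 |
| 2.00 | 23.6 | 48.9 |
| 2.50 | 27.6 | 41.3 |
| 3.00 | 29.1 | 34.6 |

(each reading ± 1 percentage point)

* when, up to 15 min, the flask holds most target
* the amount of target, in percent of the substrate charged, at that time
* earliest time at which at least nineteen twentieths of that best amount are there, in min
* latest time at which they still are, in min

- at the start none of the gas phase is in solution

Let f be the share of lost substrate that appears as target, read as 0.500 at the first reading. My reckoning then starts target at f·k̄ = 0.183 min⁻¹ of the charge. Two things slow this rate. The substrate's fall multiplies it by exp(−k̄t). The gas, absent from solution at first, costs a delay read as 0.106 min in the elm run. In the asked flask, twice the charge adds by my estimate 0.0485 min, a total delay shorter than the half-life, so I carry the elm percentages over to that flask. Taking the forecast's loss of 0.05 per min, I assume that making meets this loss after a 10-fold fall, which puts my estimate of the peak at 6.43 min.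

The forecast, holding that “doubling the substrate should leave percentages nearly unchanged”, gives 35% at 6.6 min, later than my 6.43 min, with a window from 4.5 min to 9.5 min.

The flask gives 34.1% at 5.98 min, with a window from 4.17 min to 8.41 min.

    gas phase ⇌ dissolved gas, rate k1*(csat - [dissolved gas]) (kL = 6.50 min⁻¹)
    substrate + dissolved gas → target (k = 7.90 M⁻¹ min⁻¹)
    substrate → side product (k = 0.180 min⁻¹)
    target → over-reaction product (k = 0.0640 min⁻¹)

Target's half-life by the path to over-reaction product is 11 min, longer than the 1.89 min of substrate under k̄, and by 15.0 min the flask makes target at 0.0537 of the rate it uses it. Carried forward, exp(−k̄t) gives 0.408% of the substrate at that time, where the flask holds 0.41%, and 2.55% at 10 min in the neighbouring reading, which holds 2.62%.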